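**Plan**
- Retrosynthetic cuts, in order: (i) the bond from ring A (the arene with one C–H) to its benzylic CH(OH) carbon; (ii) the two ester C(=O)–O bonds; (iii) the ring B aryl–CH(OH) bond.
- Enabling feature: the CH3–CH(O-acyl)–CH(OH)–aryl unit on ring A is an O-acyl (S)-lactaldehyde plus an aryl anion. Its aryl carbon lies between a ring C–H and the ester-bearing carbon, so this is the least hindered ring bond to close.
- Forward order: both arenes from 2-methoxyresorcinol (ring A iodo acid, ring B bromo aryl dioxolane); ring B side chain by aryllithium addition to a lactate aldehyde; first ester; dioxolane to acid; second ester; aldehyde. The 12-membered dilactone is the only ring formed, by Ni/Cr aryl–aldehyde coupling; hydrogenolysis ends the route.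
- Stereochemistry: ring B carbinol (R) by Felkin–Anh addition to (S)-2-silyloxypropanal from ethyl L-lactate; its methyl carbon (S to R) by Mitsunobu inversion. Ring A methyl carbon (S) from (R)-propane-1,2-diol by Mitsunobu inversion; ring A carbinol (S) by ligand-controlled Si-face arylation.

Key step: step 23

Remark: the configuration is taken as written in the SMILES, (1R,2R) in the ring B side chain and (1S,2S) in the ring A side chain (both threo). The antipode of the sulfonamide ligand that gives Si-face arylation in step 23 is assumed to be found by a trial with both enantiomers.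

**Ring A iodo acid**

Step 1
Reactants: 1 2-methoxyresorcinol
Product: 2 2-methoxy-1,3-bis(triisopropylsilyloxy)benzene
Conditions: TIPSCl, imidazole, DMF, rt
Reagents that add atoms: triisopropylsilyl chloride, CC(C)[Si](Cl)(C(C)C)C(C)C
Why: Imidazole-promoted O-silylation of both phenols gives bulky silyl ethers that shield C4 and C6 and are inert to the borylation that follows.

Step 2
Reactants: 2 2-methoxy-1,3-bis(triisopropylsilyloxy)benzene
Product: 4 5-iodo-2-methoxy-1,3-bis(triisopropylsilyloxy)benzene, via aryl pinacol boronate 3 (not isolated)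
Conditions: B2pin2, [Ir(OMe)(cod)]2 (cat.), 4,4'-di-tert-butyl-2,2'-bipyridine (cat.), THF, 80 °C; then CuI (cat.), 1,10-phenanthroline, KI, MeOH/THF/H2O, air, 80 °C
Reagents that add atoms: bis(pinacolato)diboron, CC1(C)OB(OC1(C)C)B1OC(C)(C)C(C)(C)O1 (boryl group of 3 only); potassium iodide, [K+].[I-] (iodine of 4)
Why: Sterically governed iridium-catalysed aromatic C–H borylation attacks only C5, the one C–H without an ortho substituent, and copper-catalysed iododeboronation then places iodine para to the methoxy group, a site that electrophilic substitution would not reach.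

Step 3
Reactants: 4 5-iodo-2-methoxy-1,3-bis(triisopropylsilyloxy)benzene
Product: 6 1,3-bis(benzyloxy)-5-iodo-2-methoxybenzene, via bis(tetrabutylammonium) diphenoxide 5 (not isolated)
Conditions: Bu4NF, THF, 0 °C; then BnBr, rt
Reagents that add atoms: tetrabutylammonium fluoride, CCCC[N+](CCCC)(CCCC)CCCC.[F-] (counter-ion of 5 only); benzyl bromide, BrCc1ccccc1
Why: Fluoride desilylation frees the diphenoxide, which undergoes Williamson O-benzylation in the same flask, so the benzyl ethers needed for the final hydrogenolysis replace the silyl groups in one operation.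

Step 4
Reactants: 6 1,3-bis(benzyloxy)-5-iodo-2-methoxybenzene
Product: 7 2,4-bis(benzyloxy)-6-iodo-3-methoxybenzaldehyde
Conditions: POCl3, DMF, 80 °C; then H2O
Reagents that add atoms: N,N-dimethylformamide, CN(C)C=O (formyl carbon); water, O (formyl oxygen)
Why: Vilsmeier–Haack formylation takes place at one of the two equivalent positions ortho and para to the benzyloxy groups, each of which is next to iodine, so the formyl and iodo groups necessarily end up on adjacent carbons.

Step 5
Reactants: 7 2,4-bis(benzyloxy)-6-iodo-3-methoxybenzaldehyde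
Product: 8 2,4-bis(benzyloxy)-6-iodo-3-methoxybenzoic acid (ring A acid)
Conditions: NaClO2, NaH2PO4, 2-methyl-2-butene, t-BuOH/THF/H2O, rt
Reagents that add atoms: sodium chlorite, [Na+].[O-]Cl=O
Why: Pinnick oxidation, with 2-methyl-2-butene trapping HOCl before it can chlorinate the free ring position, converts the aldehyde into the acid and leaves the aryl iodide and benzyl ethers alone.

**Ring B bromo aryl dioxolane**

Step 6
Reactants: 1 2-methoxyresorcinol
Product: 9 1,3-bis(benzyloxy)-2-methoxybenzene
Conditions: BnBr, K2CO3, DMF, 60 °C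
Reagents that add atoms: benzyl bromide, BrCc1ccccc1
Why: Williamson etherification of both phenols installs the protecting groups that are carried to the last step.

Step 7
Reactants: 9 1,3-bis(benzyloxy)-2-methoxybenzene
Product: 10 2,4-bis(benzyloxy)-3-methoxybenzaldehyde
Conditions: POCl3, DMF, 70 °C; then H2O
Reagents that add atoms: N,N-dimethylformamide, CN(C)C=O (formyl carbon); water, O (formyl oxygen)
Why: Vilsmeier–Haack formylation of a 1,2,3-trialkoxybenzene goes to C4, ortho to one and para to the other benzyloxy group, as it does with 1,2,3-trimethoxybenzene.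

Step 8
Reactants: 10 2,4-bis(benzyloxy)-3-methoxybenzaldehyde
Product: 11 2,4-bis(benzyloxy)-5-iodo-3-methoxybenzaldehyde
Conditions: NIS, CF3CO2H (cat.), MeCN, rt
Reagents that add atoms: N-iodosuccinimide, O=C1CCC(=O)N1I
Why: Acid-activated N-iodosuccinimide iodinates by electrophilic aromatic substitution at C5, the position ortho and para to the two benzyloxy groups and meta to the deactivating formyl group.

Step 9
Reactants: 11 2,4-bis(benzyloxy)-5-iodo-3-methoxybenzaldehyde
Product: 12 2-[2,4-bis(benzyloxy)-5-iodo-3-methoxyphenyl]-1,3-dioxolane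
Conditions: ethylene glycol, p-TsOH (cat.), toluene, reflux with azeotropic removal of water
Reagents that add atoms: ethylene glycol, OCCO
Why: Acid-catalysed acetalisation masks the future ring B carboxyl carbon as a dioxolane that tolerates carbonate base, N-bromosuccinimide and organolithium reagents.

Step 10
Reactants: 12 2-[2,4-bis(benzyloxy)-5-iodo-3-methoxyphenyl]-1,3-dioxolane
Product: 13 2-[2,4,5-tris(benzyloxy)-3-methoxyphenyl]-1,3-dioxolane
Conditions: BnOH, CuI (cat.), 3,4,7,8-tetramethyl-1,10-phenanthroline (cat.), Cs2CO3, toluene, 110 °C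
Reagents that add atoms: benzyl alcohol, OCc1ccccc1
Why: Copper-catalysed Ullmann-type C–O coupling of an aryl iodide with a primary alcohol installs the fourth ring oxygen directly as its benzyl ether.

Step 11
Reactants: 13 2-[2,4,5-tris(benzyloxy)-3-methoxyphenyl]-1,3-dioxolane
Product: 14 2-[2,4,5-tris(benzyloxy)-6-bromo-3-methoxyphenyl]-1,3-dioxolane
Conditions: NBS, DMF, 0 °C to rt, dark
Reagents that add atoms: N-bromosuccinimide, O=C1CCC(=O)N1Br
Why: Electrophilic bromination can only occur at the single remaining ring C–H, which is activated by the ortho benzyloxy and para methoxy groups, and DMF keeps the medium non-acidic for the acetal.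

**Chiral pieces**

Step 12
Reactants: 15 ethyl L-lactate
Product: 16 ethyl (S)-2-(tert-butyldiphenylsilyloxy)propanoate
Conditions: TBDPSCl, imidazole, DMF, rt
Reagents that add atoms: tert-butyl(chloro)diphenylsilane, CC(C)(C)[Si](Cl)(c1ccccc1)c1ccccc1
Why: Imidazole-promoted silylation protects the lactate hydroxyl with a bulky, non-chelating group that later enforces Felkin–Anh addition.

Step 13
Reactants: 16 ethyl (S)-2-(tert-butyldiphenylsilyloxy)propanoate
Product: 17 (S)-2-(tert-butyldiphenylsilyloxy)propanal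
Conditions: i-Bu2AlH, CH2Cl2, −78 °C; aq. potassium sodium tartrate
Reagents that add atoms: none
Why: Partial ester reduction with one equivalent of i-Bu2AlH at −78 °C stops at the aluminium hemiacetal, which gives the aldehyde on hydrolysis without loss of configuration at the α-carbon.

Step 14
Reactants: 18 (R)-propane-1,2-diol
Product: 19 (R)-1-(tert-butyldimethylsilyloxy)propan-2-ol
Conditions: TBSCl (1 equiv), imidazole, CH2Cl2, 0 °C
Reagents that add atoms: tert-butyl(chloro)dimethylsilane, CC(C)(C)[Si](C)(C)Cl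
Why: Silylation with one equivalent of silyl chloride at 0 °C is selective for the primary hydroxyl of the 1,2-diol, leaving the secondary (R)-carbinol free for the later Mitsunobu reaction.

**Assembly**

Step 15
Reactants: 14 2-[2,4,5-tris(benzyloxy)-6-bromo-3-methoxyphenyl]-1,3-dioxolane; 17 (S)-2-(tert-butyldiphenylsilyloxy)propanal
Product: 21 (1R,2S)-2-(tert-butyldiphenylsilyloxy)-1-[2,3,5-tris(benzyloxy)-6-(1,3-dioxolan-2-yl)-4-methoxyphenyl]propan-1-ol, via aryllithium 20 (not isolated)
Conditions: n-BuLi, THF, −78 °C; then 17, −78 °C; aq. NH4Cl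
Reagents that add atoms: n-butyllithium, [Li]CCCC (lithium of 20 only)
Why: Bromine–lithium exchange followed by 1,2-addition to the aldehyde forms the ring B aryl–carbinol bond, and the new (R)-centre results from Felkin–Anh attack anti to the non-chelating silyloxy group of the (S)-aldehyde (anti, erythro adduct), the minor epimer being removable by chromatography on base-washed silica.

Step 16
Reactants: 21 (1R,2S)-silyloxy benzylic alcohol
Product: 22 2-{2,3,5-tris(benzyloxy)-6-[(1R,2S)-1-(benzyloxymethoxy)-2-(tert-butyldiphenylsilyloxy)propyl]-4-methoxyphenyl}-1,3-dioxolane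
Conditions: BnOCH2Cl, i-Pr2NEt, Bu4NI (cat.), CH2Cl2, 40 °C
Reagents that add atoms: benzyl chloromethyl ether, ClCOCc1ccccc1
Why: Alkoxymethylation under amine base protects the hindered benzylic hydroxyl without forming an alkoxide, so the neighbouring silyl group cannot migrate, and the benzyloxymethyl group can leave in the final hydrogenolysis.

Step 17
Reactants: 22 benzyloxymethyl ether
Product: 23 (1R,2S)-1-(benzyloxymethoxy)-1-[2,3,5-tris(benzyloxy)-6-(1,3-dioxolan-2-yl)-4-methoxyphenyl]propan-2-ol
Conditions: Bu4NF, THF, rt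
Reagents that add atoms: none
Why: Fluoride-mediated desilylation frees the C2 hydroxyl while the acetal, benzyloxymethyl and benzyl ethers are untouched.

Step 18
Reactants: 23 (1R,2S)-alcohol; 8 ring A acid
Product: 24 (1R,2R)-1-(benzyloxymethoxy)-1-[2,3,5-tris(benzyloxy)-6-(1,3-dioxolan-2-yl)-4-methoxyphenyl]propan-2-yl 2,4-bis(benzyloxy)-6-iodo-3-methoxybenzoate
Conditions: PPh3, DIAD, toluene, 0 °C (betaine preformed); 23, then 8 added slowly; rt
Reagents that add atoms: none
Why: Mitsunobu esterification lets the acidic, doubly ortho-substituted benzoic acid act as the nucleophile in an SN2 displacement of the alkoxyphosphonium group, which avoids acylation by a hindered acyl donor and inverts C2 from (S) to (R), giving the threo arrangement of the ring B side chain.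

Step 19
Reactants: 24 ring A ester with aryl dioxolane
Product: 26 2,4,5-tris(benzyloxy)-6-[(1R,2R)-1-(benzyloxymethoxy)-2-{[2,4-bis(benzyloxy)-6-iodo-3-methoxybenzoyl]oxy}propyl]-3-methoxybenzoic acid, via ring B aldehyde 25 (not isolated)
Conditions: aq. HCl (1 M), THF, rt; then NaClO2, NaH2PO4, 2-methyl-2-butene, t-BuOH/H2O, rt
Reagents that add atoms: water, O (carbonyl oxygen); sodium chlorite, [Na+].[O-]Cl=O (hydroxyl oxygen)
Why: Dilute aqueous acid hydrolyses the electron-rich aryl dioxolane much faster than the formaldehyde-derived benzyloxymethyl acetal, and Pinnick oxidation of the crude aldehyde gives the acid without affecting the ester, the aryl iodide or the ethers.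

Step 20
Reactants: 26 ring B acid; 19 (R)-1-(tert-butyldimethylsilyloxy)propan-2-ol
Product: 27 (S)-1-(tert-butyldimethylsilyloxy)propan-2-yl ester of acid 26
Conditions: PPh3, DIAD, THF, 0 °C to rt
Reagents that add atoms: none
Why: A second Mitsunobu esterification joins the hindered ring B acid to the secondary alcohol by SN2 attack of the carboxylate with inversion, so the (R)-alcohol gives the (S)-configured ester carbon of the future lactaldehyde unit.

Step 21
Reactants: 27 silyl ether diester
Product: 28 (S)-1-hydroxypropan-2-yl ester of acid 26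
Conditions: HF·pyridine, pyridine, THF, 0 °C to rt
Reagents that add atoms: none
Why: Buffered HF·pyridine cleaves the primary silyl ether under mildly acidic conditions in which the hindered aroyl group should not migrate to the freed primary hydroxyl.

Step 22
Reactants: 28 primary alcohol diester
Product: 29 (S)-1-oxopropan-2-yl ester of acid 26 (open-chain iodo aldehyde diester)
Conditions: Dess–Martin periodinane, CH2Cl2, 0 °C to rt; used at once
Reagents that add atoms: none
Why: Dess–Martin oxidation of the primary alcohol gives the α-acyloxy aldehyde under neutral conditions that should not epimerise the adjacent stereocentre.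

Step 23
Reactants: 29 open-chain iodo aldehyde diester
Product: 30 protected 12-membered dilactone with five phenolic O-benzyl groups, O-benzyloxymethyl on the ring B (R)-carbinol and a free hydroxyl on the new ring A (S)-carbinol
Conditions: CrCl2 (excess), NiCl2(2,9-dimethyl-1,10-phenanthroline) (cat.), chiral oxazoline–sulfonamide ligand N-[2-(4-isopropyl-4,5-dihydrooxazol-2-yl)-6-methylphenyl]methanesulfonamide (antipode giving Si-face arylation), Et3N, THF, rt; 29 added over 12 h to 2 mM
Reagents that add atoms: none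
Why: CrCl2 reduces the nickel catalyst to zerovalent nickel, which inserts into the ring A C–I bond; the aryl group passes to trivalent chromium, and the arylchromium, bound to the deprotonated sulfonamide ligand, adds to the tethered aldehyde while ignoring both esters. The closest known reaction type is the intramolecular Nozaki–Hiyama–Kishi macrocyclisation of sp2 iodides onto aldehydes, including its chiral sulfonamide ligand-controlled variant. The 12-membered dilactone closes in a 12-exo-trig mode, favoured over oligomerisation by slow addition to high dilution and by the reacting aryl carbon having a C–H as one ortho neighbour. The new (S)-carbinol arises from Si-face attack imposed by the chiral ligand on chromium, which has to override the Felkin–Anh (erythro) preference of the α-acyloxy aldehyde. The chromium alkoxide is too weakly nucleophilic to attack the ortho ester, so no phthalide should form and the ring stays closed.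

Step 24
Reactants: 30 protected dilactone
Product: 31 CNP0086623.3 (target)
Conditions: H2 (1 atm), Pd/C, EtOAc/MeOH, rt; degassed work-up
Reagents that add atoms: none
Why: Palladium-catalysed hydrogenolysis removes the five aryl benzyl ethers and the benzyloxymethyl group (whose hemiacetal loses formaldehyde) under neutral conditions in which the two lactones and both secondary benzylic alcohols should persist.

**Compound list**

1 | 2-methoxyresorcinol (2-methoxybenzene-1,3-diol) | COc1c(O)cccc1O | starting material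
2 | 2-methoxy-1,3-bis(triisopropylsilyloxy)benzene | COc1c(O[Si](C(C)C)(C(C)C)C(C)C)cccc1O[Si](C(C)C)(C(C)C)C(C)C | intermediate
3 | 2-[4-methoxy-3,5-bis(triisopropylsilyloxy)phenyl]-4,4,5,5-tetramethyl-1,3,2-dioxaborolane (formed in situ) | COc1c(O[Si](C(C)C)(C(C)C)C(C)C)cc(B2OC(C)(C)C(C)(C)O2)cc1O[Si](C(C)C)(C(C)C)C(C)C | intermediate
4 | 5-iodo-2-methoxy-1,3-bis(triisopropylsilyloxy)benzene | COc1c(O[Si](C(C)C)(C(C)C)C(C)C)cc(I)cc1O[Si](C(C)C)(C(C)C)C(C)C | intermediate
5 | bis(tetrabutylammonium) 5-iodo-2-methoxybenzene-1,3-diolate (formed in situ) | COc1c([O-])cc(I)cc1[O-].CCCC[N+](CCCC)(CCCC)CCCC.CCCC[N+](CCCC)(CCCC)CCCC | intermediate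
6 | 1,3-bis(benzyloxy)-5-iodo-2-methoxybenzene | COc1c(OCc2ccccc2)cc(I)cc1OCc3ccccc3 | intermediate
7 | 2,4-bis(benzyloxy)-6-iodo-3-methoxybenzaldehyde | COc1c(OCc2ccccc2)cc(I)c(C=O)c1OCc3ccccc3 | intermediate
8 | 2,4-bis(benzyloxy)-6-iodo-3-methoxybenzoic acid | COc1c(OCc2ccccc2)cc(I)c(C(=O)O)c1OCc3ccccc3 | intermediate
9 | 1,3-bis(benzyloxy)-2-methoxybenzene | COc1c(OCc2ccccc2)cccc1OCc3ccccc3 | intermediate
10 | 2,4-bis(benzyloxy)-3-methoxybenzaldehyde | COc1c(OCc2ccccc2)ccc(C=O)c1OCc3ccccc3 | intermediate
11 | 2,4-bis(benzyloxy)-5-iodo-3-methoxybenzaldehyde | COc1c(OCc2ccccc2)c(I)cc(C=O)c1OCc3ccccc3 | intermediate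
12 | 2-[2,4-bis(benzyloxy)-5-iodo-3-methoxyphenyl]-1,3-dioxolane | COc1c(OCc2ccccc2)c(I)cc(C3OCCO3)c1OCc4ccccc4 | intermediate
13 | 2-[2,4,5-tris(benzyloxy)-3-methoxyphenyl]-1,3-dioxolane | COc1c(OCc2ccccc2)c(OCc3ccccc3)cc(C4OCCO4)c1OCc5ccccc5 | intermediate
14 | 2-[2,4,5-tris(benzyloxy)-6-bromo-3-methoxyphenyl]-1,3-dioxolane | COc1c(OCc2ccccc2)c(OCc3ccccc3)c(Br)c(C4OCCO4)c1OCc5ccccc5 | intermediate
15 | ethyl L-lactate (ethyl (S)-2-hydroxypropanoate) | C[C@H](O)C(=O)OCC | starting material
16 | ethyl (S)-2-(tert-butyldiphenylsilyloxy)propanoate | C[C@H](O[Si](c1ccccc1)(c2ccccc2)C(C)(C)C)C(=O)OCC | intermediate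
17 | (S)-2-(tert-butyldiphenylsilyloxy)propanal | C[C@H](O[Si](c1ccccc1)(c2ccccc2)C(C)(C)C)C=O | intermediate
18 | (R)-propane-1,2-diol | C[C@@H](O)CO | starting material
19 | (R)-1-(tert-butyldimethylsilyloxy)propan-2-ol | C[C@@H](O)CO[Si](C)(C)C(C)(C)C | intermediate
20 | [2,3,5-tris(benzyloxy)-6-(1,3-dioxolan-2-yl)-4-methoxyphenyl]lithium (formed in situ) | [Li]c1c(OCc2ccccc2)c(OCc3ccccc3)c(OC)c(OCc4ccccc4)c1C5OCCO5 | intermediate
21 | (1R,2S)-2-(tert-butyldiphenylsilyloxy)-1-[2,3,5-tris(benzyloxy)-6-(1,3-dioxolan-2-yl)-4-methoxyphenyl]propan-1-ol | C[C@H](O[Si](c1ccccc1)(c2ccccc2)C(C)(C)C)[C@H](O)c3c(OCc4ccccc4)c(OCc5ccccc5)c(OC)c(OCc6ccccc6)c3C7OCCO7 | intermediate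
22 | 2-{2,3,5-tris(benzyloxy)-6-[(1R,2S)-1-(benzyloxymethoxy)-2-(tert-butyldiphenylsilyloxy)propyl]-4-methoxyphenyl}-1,3-dioxolane | C[C@H](O[Si](c1ccccc1)(c2ccccc2)C(C)(C)C)[C@H](OCOCc8ccccc8)c3c(OCc4ccccc4)c(OCc5ccccc5)c(OC)c(OCc6ccccc6)c3C7OCCO7 | intermediate
23 | (1R,2S)-1-(benzyloxymethoxy)-1-[2,3,5-tris(benzyloxy)-6-(1,3-dioxolan-2-yl)-4-methoxyphenyl]propan-2-ol | C[C@H](O)[C@H](OCOCc8ccccc8)c3c(OCc4ccccc4)c(OCc5ccccc5)c(OC)c(OCc6ccccc6)c3C7OCCO7 | intermediate
24 | (1R,2R)-1-(benzyloxymethoxy)-1-[2,3,5-tris(benzyloxy)-6-(1,3-dioxolan-2-yl)-4-methoxyphenyl]propan-2-yl 2,4-bis(benzyloxy)-6-iodo-3-methoxybenzoate | COc1c(OCc2ccccc2)cc(I)c(c1OCc3ccccc3)C(=O)O[C@H](C)[C@H](OCOCc8ccccc8)c4c(OCc5ccccc5)c(OCc6ccccc6)c(OC)c(OCc7ccccc7)c4C9OCCO9 | intermediate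
25 | (1R,2R)-1-(benzyloxymethoxy)-1-[2,3,5-tris(benzyloxy)-6-formyl-4-methoxyphenyl]propan-2-yl 2,4-bis(benzyloxy)-6-iodo-3-methoxybenzoate (formed in situ) | COc1c(OCc2ccccc2)cc(I)c(c1OCc3ccccc3)C(=O)O[C@H](C)[C@H](OCOCc8ccccc8)c4c(OCc5ccccc5)c(OCc6ccccc6)c(OC)c(OCc7ccccc7)c4C=O | intermediate
26 | 2,4,5-tris(benzyloxy)-6-[(1R,2R)-1-(benzyloxymethoxy)-2-{[2,4-bis(benzyloxy)-6-iodo-3-methoxybenzoyl]oxy}propyl]-3-methoxybenzoic acid | COc1c(OCc2ccccc2)cc(I)c(c1OCc3ccccc3)C(=O)O[C@H](C)[C@H](OCOCc8ccccc8)c4c(OCc5ccccc5)c(OCc6ccccc6)c(OC)c(OCc7ccccc7)c4C(=O)O | intermediate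
27 | (S)-1-(tert-butyldimethylsilyloxy)propan-2-yl ester of acid 26 | COc1c(OCc2ccccc2)cc(I)c(c1OCc3ccccc3)C(=O)O[C@H](C)[C@H](OCOCc8ccccc8)c4c(OCc5ccccc5)c(OCc6ccccc6)c(OC)c(OCc7ccccc7)c4C(=O)O[C@@H](C)CO[Si](C)(C)C(C)(C)C | intermediate
28 | (S)-1-hydroxypropan-2-yl ester of acid 26 | COc1c(OCc2ccccc2)cc(I)c(c1OCc3ccccc3)C(=O)O[C@H](C)[C@H](OCOCc8ccccc8)c4c(OCc5ccccc5)c(OCc6ccccc6)c(OC)c(OCc7ccccc7)c4C(=O)O[C@@H](C)CO | intermediate
29 | (S)-1-oxopropan-2-yl ester of acid 26 (open-chain iodo aldehyde diester) | COc1c(OCc2ccccc2)cc(I)c(c1OCc3ccccc3)C(=O)O[C@H](C)[C@H](OCOCc8ccccc8)c4c(OCc5ccccc5)c(OCc6ccccc6)c(OC)c(OCc7ccccc7)c4C(=O)O[C@@H](C)C=O | intermediate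
30 | protected 12-membered dilactone: five O-benzyl groups, O-benzyloxymethyl on the ring B (R)-carbinol, free ring A (S)-carbinol | COc1c(OCc2ccccc2)cc3c(c1OCc4ccccc4)C(=O)O[C@H](C)[C@H](OCOCc5ccccc5)c6c(OCc7ccccc7)c(OCc8ccccc8)c(OC)c(OCc9ccccc9)c6C(=O)O[C@@H](C)[C@H]3O | intermediate
31 | CNP0086623.3 | COc1c(O)cc2c(c1O)C(=O)O[C@H](C)[C@H](O)c1c(O)c(O)c(OC)c(O)c1C(=O)O[C@@H](C)[C@H]2O | target

**Step count and risks**

Total: 24 steps. Longest linear sequence: 16 steps (steps 6–11, then 15–24, from 2-methoxyresorcinol).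

Steps most likely to fail:

1. Step 23. Facial selectivity may be poor if the Felkin–Anh bias of the α-acyloxy aldehyde overrides the ligand, and oligomerisation may compete with ring closure. Fallback: set the carbinol by reduction instead of by C–C bond formation. From 29, the coupling is run without the chiral ligand (CrCl2, NiCl2 cat., DMF/THF, high dilution) and the erythro product, the ring A (R)-carbinol epimer of the dilactone F1, is accepted. It is oxidised with Dess–Martin periodinane to the macrocyclic aryl ketone F2. Reduction with NaBH4 in MeOH/THF at −78 °C, hydride arriving anti to the acyloxy group (polar Felkin–Anh), should give the threo carbinol and so return to 30.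

2. Step 18. The SN2 displacement at the hindered C2 carbinol carbon may be slow, with elimination or return of unchanged alcohol. Fallback: invert the alcohol by oxidation and reduction, then form the ester by acyl substitution with retention. From 23, Dess–Martin oxidation gives the methyl ketone (R)-1-(benzyloxymethoxy)-1-[2,3,5-tris(benzyloxy)-6-(1,3-dioxolan-2-yl)-4-methoxyphenyl]propan-2-one F3. Reduction with LiBH(s-Bu)3 in THF at −78 °C (Felkin–Anh, alkoxy group anti to hydride) should give the threo (1R,2R)-alcohol F4. Acid 8 is converted with (COCl)2 and catalytic DMF into 2,4-bis(benzyloxy)-6-iodo-3-methoxybenzoyl chloride F5, which acylates the sodium alkoxide of F4 (NaN(SiMe3)2, THF, −78 to 0 °C) to rejoin the route at 24.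

3. Step 10. The C–O coupling may stall at the electron-rich, ortho-substituted aryl iodide, or iodine may be lost by reduction. Fallback: make the phenol by metalation and oxidation, then alkylate. From 12, iodine–lithium exchange (n-BuLi, THF, −78 °C), borylation with B(OMe)3 and oxidation with H2O2/NaOH give 2,4-bis(benzyloxy)-5-(1,3-dioxolan-2-yl)-3-methoxyphenol F6. Benzylation (BnBr, K2CO3, DMF) returns to 13.

**Further compounds**

F1 | step 23 | ring A (R)-carbinol (erythro) epimer of dilactone 30 | COc1c(OCc2ccccc2)cc3c(c1OCc4ccccc4)C(=O)O[C@H](C)[C@H](OCOCc5ccccc5)c6c(OCc7ccccc7)c(OCc8ccccc8)c(OC)c(OCc9ccccc9)c6C(=O)O[C@@H](C)[C@@H]3O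
F2 | step 23 | macrocyclic aryl ketone (ring A carbinol of 30 oxidised to C=O) | COc1c(OCc2ccccc2)cc3c(c1OCc4ccccc4)C(=O)O[C@H](C)[C@H](OCOCc5ccccc5)c6c(OCc7ccccc7)c(OCc8ccccc8)c(OC)c(OCc9ccccc9)c6C(=O)O[C@@H](C)C3=O
F3 | step 18 | (R)-1-(benzyloxymethoxy)-1-[2,3,5-tris(benzyloxy)-6-(1,3-dioxolan-2-yl)-4-methoxyphenyl]propan-2-one | CC(=O)[C@H](OCOCc8ccccc8)c3c(OCc4ccccc4)c(OCc5ccccc5)c(OC)c(OCc6ccccc6)c3C7OCCO7
F4 | step 18 | (1R,2R)-1-(benzyloxymethoxy)-1-[2,3,5-tris(benzyloxy)-6-(1,3-dioxolan-2-yl)-4-methoxyphenyl]propan-2-ol | C[C@@H](O)[C@H](OCOCc8ccccc8)c3c(OCc4ccccc4)c(OCc5ccccc5)c(OC)c(OCc6ccccc6)c3C7OCCO7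
F5 | step 18 | 2,4-bis(benzyloxy)-6-iodo-3-methoxybenzoyl chloride | COc1c(OCc2ccccc2)cc(I)c(C(=O)Cl)c1OCc3ccccc3
F6 | step 10 | 2,4-bis(benzyloxy)-5-(1,3-dioxolan-2-yl)-3-methoxyphenol | COc1c(OCc2ccccc2)c(O)cc(C3OCCO3)c1OCc4ccccc4
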